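Its constants stand for no real mixture.

What I wanted first was the leftover: the fraction of substrate still in each flask after 4.0 d.

    initiator → 2 initiating radical (k1 = 2.01 × 10⁻⁵ /min)
    substrate + second chain carrier → released group + first chain carrier (k2 = 3.45 × 10⁵ /M/min)
    crystals ⇌ released group, rate k3*(cs3 - [released group]) while solid is left; crystals form when [released group] > cs3 (cs3 = 0.37 mM, k3 = 0.00227 /min)
    2 first chain carrier → ended chains (k4 = 7.6 × 10⁸ /M/s)
    reagent + first chain carrier ⇌ target + second chain carrier (K5 = 0.036, k5 = 5.80 × 10⁵ /M/min)
    substrate + initiating radical → capped initiator + first chain carrier (k6 = 6.74 × 10⁵ /M/s)

the same everywhere: reagent 44.0 mM; initiator 0.62 mM; time 4.0 d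

|  | substrate |
|---|---|
| birch | 1.2 mM |
| maple | 4.0 mM |
| oak | 12 mM |

- amount of target at the end, in percent of the substrate charged for birch, maple, oak, in this order
- the course of these numbers from the first flask to the last (hardly changes / falls, then rises / falls all the way / rises all the way / rises, then falls)

- in percentages every species weighs as the substrate in it: one ended chains counts as two
- for released group the crystals are counted in
- a doubled species enters its step squared and goes two at a time
- as a solid, counted per litre of solution: crystals
- "hardly changes" means that all values lie within two and a half points (for a concentration: within two and a half percent of the largest)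
- run time (birch): 4.0 d

I held the radical supply steady. The initiator's half-life by its own step, 24 d, is longer than the run. So I set initiation equal to termination, which put first chain carrier at 5.23 × 10⁻⁷ mM. Reagent was charged above the largest substrate charge, so I held it constant too. By that reckoning the forward reagent step ran at 19.2 mM/d.

With target and substrate at equal concentrations, second chain carrier reacts with target 46.7 times as fast as with substrate. This is the selectivity factor, s. I called the forward turnover over the run, counted in charges of substrate, the chain budget: 64.0 for birch, 19.2 for maple, 6.40 for oak.

With f the fraction left and target taken as the rest, integration gave s·ln(1/f) − (s − 1)(1 − f) = budget. Leaving 50.0% costs 9.52, leaving 25.0% costs 30.5, leaving 12.5% costs 57.1, and leaving 6.25% costs 86.6.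

One number was not enough. Two radicals came from each initiator lost, and I let each spend a substrate that finished in ended chains, not target. That share is 11.3% in birch, 3.39% in maple and 1.13% in oak. Subtracting it, I expected target of 76.2% to 82.5% in birch and 46.6% to 71.6% in maple. For oak I expected under 48.9%. I committed to a falling row.

The forecast read 84%, 62%, 40%, falls all the way: “The chain's total throughput over four days is therefore limited”.

The simulation gave 83.3%, 62.5%, 40.4%, falls all the way. Birch stood just above my range, with 5.43% of its substrate left and 11.3% in ended chains. Maple kept 34.1% of its substrate. Put through the same equation, that fraction costs a budget of 20.1, against maple's budget of 19.2.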